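**Retrosynthetic overview**

- The side-chain hydrogen sulfate, the C3 hydroxymethyl group and the phenol are unmasked last. They trace back to a 2,3-dihydrobenzofuran carrying a methyl propanoate at C5, CH2OTBS at C3 and an aryl mesylate on the C2 aryl group.
- Feature the strategy rests on: in ring A, C3a and C7a are neighbours and C7a is flanked by the C7 methoxy group. C3a–C3 and C7a–O1 are therefore the ortho C–H and ipso C–I positions of a 2-methoxyaryl iodide, and O1–C2–C3 is a cis-2,3-disubstituted epoxide.
- Key disconnection: palladium/norbornene annulation of that aryl iodide with the enantiopure cis-epoxide. It forms C3a–C3 (inversion at C3) and C7a–O1 (retention at C2) and closes the dihydrofuran ring, the only ring made; both benzene rings are bought.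
- Aryl iodide: from 3-methoxy-4-nitrobenzaldehyde by olefination, hydrogenation and Sandmeyer iodination.
- Epoxide: from vanillin by mesylation, Z-selective olefination, reduction, Sharpless epoxidation (sets C2 and the centre to be inverted) and silylation.

Key step: step 9

Assumption: the target is taken as the free hydrogen sulfate exactly as drawn; the sulfate is carried as its sodium salt and protonated only in the last operation.

**Route**

Step 1
Reactants: 1 3-methoxy-4-nitrobenzaldehyde; 2 trimethyl phosphonoacetate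
Product: 3 methyl (E)-3-(3-methoxy-4-nitrophenyl)prop-2-enoate
Conditions: NaH, THF, 0 °C → rt
Reagents that add atoms: none
Why: Horner–Wadsworth–Emmons olefination of a non-enolisable, electron-poor aldehyde with a stabilised phosphonate anion should give the E-enoate; the geometry is of no consequence because the alkene is saturated in step 2.

Step 2
Reactants: 3 methyl (E)-3-(3-methoxy-4-nitrophenyl)prop-2-enoate
Product: 4 methyl 3-(4-amino-3-methoxyphenyl)propanoate
Conditions: H2 (1 atm), 10 % Pd/C, MeOH–EtOAc, rt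
Reagents that add atoms: none
Why: Catalytic hydrogenation over palladium should reduce the nitro group and the conjugated alkene in one operation while the ester and aryl ether are inert.

Step 3
Reactants: 4 methyl 3-(4-amino-3-methoxyphenyl)propanoate
Product: 6 methyl 3-(4-iodo-3-methoxyphenyl)propanoate, via arenediazonium hydrogensulfate 5 (not isolated)
Conditions: NaNO2, H2SO4 (aq), MeCN, 0 °C; then KI, 0 °C → rt
Reagents that add atoms: potassium iodide, [K+].[I-] (iodine of 6); sodium nitrite, [Na+].[O-]N=O (second nitrogen of 5); sulfuric acid, OS(=O)(=O)O (counter-ion of 5)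
Why: Diazotisation followed by iodide displacement of dinitrogen (Sandmeyer-type iodination, which needs no copper) should place iodine para to the side chain and ortho to the methoxy group.

Step 4
Reactants: 7 vanillin
Product: 8 4-formyl-2-methoxyphenyl methanesulfonate
Conditions: MsCl, Et3N, CH2Cl2, 0 °C
Reagents that add atoms: methanesulfonyl chloride, CS(=O)(=O)Cl
Why: Sulfonylation of the phenol makes the guaiacyl ring electron-poor, which should keep the later benzylic epoxide from ionising, and the aryl mesylate tolerates the hydride, titanium and palladium reagents that follow.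

Step 5
Reactants: 8 4-formyl-2-methoxyphenyl methanesulfonate; 9 methyl 2-[bis(2,2,2-trifluoroethoxy)phosphoryl]acetate
Product: 10 methyl (Z)-3-(3-methoxy-4-methylsulfonyloxyphenyl)prop-2-enoate
Conditions: KN(SiMe3)2, 18-crown-6, THF, −78 °C
Reagents that add atoms: none
Why: Still–Gennari olefination: the trifluoroethyl phosphonate with a dissociated potassium counter-ion eliminates under kinetic control and should give the Z-enoate from an aryl aldehyde.

Step 6
Reactants: 10 methyl (Z)-3-(3-methoxy-4-methylsulfonyloxyphenyl)prop-2-enoate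
Product: 11 4-[(Z)-3-hydroxyprop-1-en-1-yl]-2-methoxyphenyl methanesulfonate
Conditions: iBu2AlH (2.3 equiv), CH2Cl2, −78 °C; aqueous potassium sodium tartrate
Reagents that add atoms: none
Why: 1,2-Reduction of the enoate with iBu2AlH at low temperature should give the allylic alcohol without isomerising the Z-alkene or touching the aryl sulfonate.

Step 7
Reactants: 11 4-[(Z)-3-hydroxyprop-1-en-1-yl]-2-methoxyphenyl methanesulfonate
Product: 12 4-[(2R,3S)-3-(hydroxymethyl)oxiran-2-yl]-2-methoxyphenyl methanesulfonate (cis)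
Conditions: Ti(OiPr)4 (1.0 equiv), L-(+)-diisopropyl tartrate (1.2 equiv), tBuOOH (anhydrous, 2 equiv), 4 Å molecular sieves, CH2Cl2, −20 °C
Reagents that add atoms: tert-butyl hydroperoxide, CC(C)(C)OO
Why: Sharpless asymmetric epoxidation: the titanium–L-(+)-tartrate complex should deliver oxygen to one face of the Z-allylic alcohol and give the cis-epoxy alcohol with the aryl-bearing carbon R (future C2) and the CH2OH-bearing carbon S (future C3, to be inverted).

Step 8
Reactants: 12 4-[(2R,3S)-3-(hydroxymethyl)oxiran-2-yl]-2-methoxyphenyl methanesulfonate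
Product: 13 4-[(2R,3S)-3-(tert-butyldimethylsilyloxymethyl)oxiran-2-yl]-2-methoxyphenyl methanesulfonate
Conditions: TBSCl, imidazole, CH2Cl2, 0 °C → rt
Reagents that add atoms: tert-butyldimethylsilyl chloride, CC(C)(C)[Si](C)(C)Cl
Why: Silylation of the primary alcohol should block Payne rearrangement under the basic conditions of step 9 and keeps this hydroxyl distinct from the side-chain alcohol that is sulfated later.

Step 9
Reactants: 6 methyl 3-(4-iodo-3-methoxyphenyl)propanoate; 13 4-[(2R,3S)-3-(tert-butyldimethylsilyloxymethyl)oxiran-2-yl]-2-methoxyphenyl methanesulfonate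
Product: 14 methyl 3-[(2S,3R)-3-(tert-butyldimethylsilyloxymethyl)-7-methoxy-2-(3-methoxy-4-methylsulfonyloxyphenyl)-2,3-dihydro-1-benzofuran-5-yl]propanoate
Conditions: 6 (1.0 equiv), 13 (1.5 equiv), Pd(OAc)2 (10 mol %), XPhos (2-dicyclohexylphosphino-2',4',6'-triisopropylbiphenyl, 20 mol %), potassium 5-norbornene-2-carboxylate (50 mol %), K2CO3 (2 equiv), N-methylpyrrolidone, 70 °C
Reagents that add atoms: none
Why: Proposed new method: oxidative addition of 6 to zerovalent palladium, norbornene insertion and carboxylate-assisted palladation of the only free ortho C–H (C3a) should give the divalent aryl–norbornyl palladacycle, which is expected to open epoxide 13 by SN2 attack at the CH2OSi-bearing carbon (tetravalent palladium), form C3a–C3 by reductive elimination, lose norbornene by beta-carbon elimination and form C7a–O1 by C–O reductive elimination from the divalent arylpalladium alkoxide. The closest known reaction type is the palladium/norbornene (Catellani-type) annulation of ortho-substituted aryl iodides with terminal epoxides to 2,3-dihydrobenzofurans; alkylation by the secondary carbon of a 1,2-disubstituted epoxide is the untested extension. The dihydrofuran ring closes by intramolecular C(aryl)–O reductive elimination at the ipso carbon from a six-membered oxapalladacycle. C3 is set by stereospecific inversion at the attacked epoxide carbon and C2 is carried with retention from step 7, so the cis-epoxide should give the trans (2S,3R) ring. The step needs opening at the CH2OSi carbon and not at the benzylic one: the para-mesyloxy group suppresses benzylic C–O ionisation so that a tight SN2 transition state is kept, the bulky palladacycle should prefer the carbon flanked by a freely rotating CH2O group over the one flanked by the aryl ring, and the C7 methoxy group of 6 leaves a single ortho C–H and forces norbornene extrusion after one alkylation; this regiochemistry is not secured by precedent.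

Step 10
Reactants: 14 methyl 3-[(2S,3R)-3-(tert-butyldimethylsilyloxymethyl)-7-methoxy-2-(3-methoxy-4-methylsulfonyloxyphenyl)-2,3-dihydro-1-benzofuran-5-yl]propanoate
Product: 15 4-[(2S,3R)-3-(tert-butyldimethylsilyloxymethyl)-5-(3-hydroxypropyl)-7-methoxy-2,3-dihydro-1-benzofuran-2-yl]-2-methoxyphenyl methanesulfonate
Conditions: LiBH4, THF, MeOH (1 equiv), 0 °C → rt
Reagents that add atoms: none
Why: LiBH4 should reduce the methyl ester to the primary alcohol chemoselectively; the silyl ether, the aryl mesylate and the two stereocentres, which carry no acidic hydrogen, are not affected.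

Step 11
Reactants: 15 4-[(2S,3R)-3-(tert-butyldimethylsilyloxymethyl)-5-(3-hydroxypropyl)-7-methoxy-2,3-dihydro-1-benzofuran-2-yl]-2-methoxyphenyl methanesulfonate
Product: 16 sodium 3-[(2S,3R)-3-(tert-butyldimethylsilyloxymethyl)-7-methoxy-2-(3-methoxy-4-methylsulfonyloxyphenyl)-2,3-dihydro-1-benzofuran-5-yl]propyl sulfate
Conditions: SO3·pyridine (3 equiv), pyridine, rt; then NaHCO3 (aq)
Reagents that add atoms: sulfur trioxide–pyridine complex, [O-]S(=O)(=O)[n+]1ccccc1; sodium hydrogencarbonate, [Na+].OC([O-])=O (sodium counter-ion)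
Why: O-Sulfation of the only free hydroxyl with the sulfur trioxide–pyridine complex should give the sulfate monoester, isolated as its sodium salt.

Step 12
Reactants: 16 sodium 3-[(2S,3R)-3-(tert-butyldimethylsilyloxymethyl)-7-methoxy-2-(3-methoxy-4-methylsulfonyloxyphenyl)-2,3-dihydro-1-benzofuran-5-yl]propyl sulfate
Product: 17 sodium 3-[(2S,3R)-3-(hydroxymethyl)-7-methoxy-2-(3-methoxy-4-methylsulfonyloxyphenyl)-2,3-dihydro-1-benzofuran-5-yl]propyl sulfate
Conditions: HF·pyridine, pyridine, THF, 0 °C → rt; NaHCO3 quench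
Reagents that add atoms: none
Why: Fluoride should cleave the primary silyl ether through the strong Si–F bond under buffered conditions that leave the sulfate monoester and the aryl sulfonate intact.

Step 13
Reactants: 17 sodium 3-[(2S,3R)-3-(hydroxymethyl)-7-methoxy-2-(3-methoxy-4-methylsulfonyloxyphenyl)-2,3-dihydro-1-benzofuran-5-yl]propyl sulfate
Product: 18 3-[(2S,3R)-2-(4-hydroxy-3-methoxyphenyl)-3-(hydroxymethyl)-7-methoxy-2,3-dihydro-1-benzofuran-5-yl]propyl hydrogen sulfate
Conditions: NaOH (2 M aq), MeOH, 60 °C; then HCl (1 M aq) to pH 1–2, 0 °C; C18 desalting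
Reagents that add atoms: none
Why: Hydroxide should cleave the aryl methanesulfonate (attack at sulfur or sulfene elimination) while the alkyl sulfate monoanion is inert to base and neither stereocentre is epimerisable, and acidification then gives the hydrogen sulfate.

**Compound list**

1 | 3-methoxy-4-nitrobenzaldehyde | COc1cc(C=O)ccc1[N+](=O)[O-] | starting material
2 | trimethyl phosphonoacetate | COC(=O)CP(=O)(OC)OC | starting material
3 | methyl (E)-3-(3-methoxy-4-nitrophenyl)prop-2-enoate | COC(=O)/C=C/c1ccc([N+](=O)[O-])c(OC)c1 | intermediate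
4 | methyl 3-(4-amino-3-methoxyphenyl)propanoate | COC(=O)CCc1ccc(N)c(OC)c1 | intermediate
5 | 2-methoxy-4-(3-methoxy-3-oxopropyl)benzenediazonium hydrogensulfate | COC(=O)CCc1ccc([N+]#N)c(OC)c1.OS(=O)(=O)[O-] | intermediate (not isolated)
6 | methyl 3-(4-iodo-3-methoxyphenyl)propanoate | COC(=O)CCc1ccc(I)c(OC)c1 | intermediate
7 | vanillin | COc1cc(C=O)ccc1O | starting material
8 | 4-formyl-2-methoxyphenyl methanesulfonate | COc1cc(C=O)ccc1OS(C)(=O)=O | intermediate
9 | methyl 2-[bis(2,2,2-trifluoroethoxy)phosphoryl]acetate | COC(=O)CP(=O)(OCC(F)(F)F)OCC(F)(F)F | starting material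
10 | methyl (Z)-3-(3-methoxy-4-methylsulfonyloxyphenyl)prop-2-enoate | COC(=O)/C=C\c1ccc(OS(C)(=O)=O)c(OC)c1 | intermediate
11 | 4-[(Z)-3-hydroxyprop-1-en-1-yl]-2-methoxyphenyl methanesulfonate | COc1cc(/C=C\CO)ccc1OS(C)(=O)=O | intermediate
12 | 4-[(2R,3S)-3-(hydroxymethyl)oxiran-2-yl]-2-methoxyphenyl methanesulfonate | COc1cc([C@H]2O[C@H]2CO)ccc1OS(C)(=O)=O | intermediate
13 | 4-[(2R,3S)-3-(tert-butyldimethylsilyloxymethyl)oxiran-2-yl]-2-methoxyphenyl methanesulfonate | COc1cc([C@H]2O[C@H]2CO[Si](C)(C)C(C)(C)C)ccc1OS(C)(=O)=O | intermediate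
14 | methyl 3-[(2S,3R)-3-(tert-butyldimethylsilyloxymethyl)-7-methoxy-2-(3-methoxy-4-methylsulfonyloxyphenyl)-2,3-dihydro-1-benzofuran-5-yl]propanoate | COc1cc([C@H]2Oc3c(OC)cc(CCC(=O)OC)cc3[C@@H]2CO[Si](C)(C)C(C)(C)C)ccc1OS(C)(=O)=O | intermediate
15 | 4-[(2S,3R)-3-(tert-butyldimethylsilyloxymethyl)-5-(3-hydroxypropyl)-7-methoxy-2,3-dihydro-1-benzofuran-2-yl]-2-methoxyphenyl methanesulfonate | COc1cc([C@H]2Oc3c(OC)cc(CCCO)cc3[C@@H]2CO[Si](C)(C)C(C)(C)C)ccc1OS(C)(=O)=O | intermediate
16 | sodium 3-[(2S,3R)-3-(tert-butyldimethylsilyloxymethyl)-7-methoxy-2-(3-methoxy-4-methylsulfonyloxyphenyl)-2,3-dihydro-1-benzofuran-5-yl]propyl sulfate | COc1cc([C@H]2Oc3c(OC)cc(CCCOS(=O)(=O)[O-])cc3[C@@H]2CO[Si](C)(C)C(C)(C)C)ccc1OS(C)(=O)=O.[Na+] | intermediate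
17 | sodium 3-[(2S,3R)-3-(hydroxymethyl)-7-methoxy-2-(3-methoxy-4-methylsulfonyloxyphenyl)-2,3-dihydro-1-benzofuran-5-yl]propyl sulfate | COc1cc([C@H]2Oc3c(OC)cc(CCCOS(=O)(=O)[O-])cc3[C@@H]2CO)ccc1OS(C)(=O)=O.[Na+] | intermediate
18 | 3-[(2S,3R)-2-(4-hydroxy-3-methoxyphenyl)-3-(hydroxymethyl)-7-methoxy-2,3-dihydro-1-benzofuran-5-yl]propyl hydrogen sulfate | COc1cc([C@H]2Oc3c(OC)cc(CCCOS(=O)(=O)O)cc3[C@@H]2CO)ccc1O | target

**Step count**

Total steps: 13. Longest linear sequence: 10 steps (vanillin 7 to 18, steps 4–13).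

**Steps most likely to fail**

1. Step 9 (the new annulation).
   - What may go wrong: the palladacycle may open the epoxide at the benzylic carbon instead of the CH2OSi-bearing one. It may also fail to alkylate a secondary carbon at all, so that hydrodeiodination of 6 and palladium-induced isomerisation of 13 take over.
   - Fallback (known chemistry): C2–C3 is made by an Evans syn-aldol reaction and C7a–O1 by intramolecular Buchwald–Hartwig etherification with retention at C2. It sets out from aniline 4, with aldehyde 8 as the aldol partner, and returns to the route at 14.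
   - Iodination of 4 ortho to the amino group (N-iodosuccinimide, MeCN) should give methyl 3-(4-amino-3-iodo-5-methoxyphenyl)propanoate F1. Sandmeyer bromination (tBuONO, CuBr2, MeCN) through 2-iodo-6-methoxy-4-(3-methoxy-3-oxopropyl)benzenediazonium bromide F2 should give methyl 3-(4-bromo-3-iodo-5-methoxyphenyl)propanoate F3.
   - Negishi-type coupling at the more reactive C–I bond with the Reformatsky reagent BrZnCH2CO2tBu (Pd2(dba)3, XPhos, THF) should give methyl 3-[4-bromo-3-(2-tert-butoxy-2-oxoethyl)-5-methoxyphenyl]propanoate F4. CF3CO2H then releases 2-[2-bromo-3-methoxy-5-(3-methoxy-3-oxopropyl)phenyl]acetic acid F5.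
   - Acylation of (S)-4-benzyl-1,3-oxazolidin-2-one through the pivalic mixed anhydride (tBuCOCl, Et3N, LiCl, THF) should give the N-arylacetyl oxazolidinone F6. Enolisation with Bu2BOTf/iPr2NEt (CH2Cl2, −78 → 0 °C) and addition to 8 should give the (2S,3S) syn-aldol adduct F7.
   - NaBH4 in THF–water removes the auxiliary reductively and leaves the methyl ester, giving the (2R,3S)-1,3-diol F8. TBSCl/imidazole silylates the primary hydroxyl to give the mono-silyl ether F9.
   - Pd(OAc)2, 2-(di-tert-butylphosphino)-1,1'-binaphthyl and Cs2CO3 in toluene at 80 °C then couple the benzylic alkoxide with the aryl bromide, with retention at the carbinol carbon, to give 14.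

2. Step 7.
   - What may go wrong: Z-disubstituted allylic alcohols are the slowest substrates of the Sharpless epoxidation, so incomplete conversion, eroded facial selectivity and titanium-mediated opening of the aryl epoxide during the long reaction time are possible.
   - Fallback: oxygen transfer to the Z-enoate instead of the allylic alcohol; it sets out from 10 and returns at 12.
   - Jacobsen–Katsuki epoxidation of 10 with NaOCl, 4-phenylpyridine N-oxide and (R,R)-N,N'-bis(3,5-di-tert-butylsalicylidene)-1,2-cyclohexanediamine manganese chloride (trivalent manganese) in CH2Cl2 at 0 °C should give methyl (2R,3R)-3-(3-methoxy-4-methylsulfonyloxyphenyl)oxirane-2-carboxylate F10.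
   - NaBH4 in MeOH at 0 °C then reduces the glycidic ester to 12.

3. Step 13.
   - What may go wrong: sulfonate cleavage may be incomplete in warm hydroxide, the dihydrofuran may open through a quinone methide once the para-phenoxide is free, and the hydrogen sulfate may hydrolyse partly during acidification.
   - Fallback: the phenol protecting group is exchanged before sulfation so that the last deprotection is neutral; it sets out from 15 and returns at 18.
   - LiN(iPr)2 (THF, −78 → 0 °C) removes the mesyl group by sulfene elimination at low temperature to give 4-[(2S,3R)-3-(tert-butyldimethylsilyloxymethyl)-5-(3-hydroxypropyl)-7-methoxy-2,3-dihydro-1-benzofuran-2-yl]-2-methoxyphenol F11. BnBr, K2CO3 in acetone alkylates the phenol only and gives the benzyl ether F12.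
   - SO3·pyridine followed by NaHCO3 gives the sodium sulfate F13, and HF·pyridine gives the desilylated sodium sulfate F14.
   - Hydrogenolysis (H2, Pd/C, MeOH) followed by the acidification and desalting of step 13 gives 18.

**Further compounds**

F1 | step 9 | methyl 3-(4-amino-3-iodo-5-methoxyphenyl)propanoate | COC(=O)CCc1cc(I)c(N)c(OC)c1
F2 | step 9 | 2-iodo-6-methoxy-4-(3-methoxy-3-oxopropyl)benzenediazonium bromide | COC(=O)CCc1cc(I)c([N+]#N)c(OC)c1.[Br-]
F3 | step 9 | methyl 3-(4-bromo-3-iodo-5-methoxyphenyl)propanoate | COC(=O)CCc1cc(I)c(Br)c(OC)c1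
F4 | step 9 | methyl 3-[4-bromo-3-(2-tert-butoxy-2-oxoethyl)-5-methoxyphenyl]propanoate | COC(=O)CCc1cc(CC(=O)OC(C)(C)C)c(Br)c(OC)c1
F5 | step 9 | 2-[2-bromo-3-methoxy-5-(3-methoxy-3-oxopropyl)phenyl]acetic acid | COC(=O)CCc1cc(CC(=O)O)c(Br)c(OC)c1
F6 | step 9 | methyl 3-[4-bromo-3-methoxy-5-{2-[(4S)-4-benzyl-2-oxo-1,3-oxazolidin-3-yl]-2-oxoethyl}phenyl]propanoate | COC(=O)CCc1cc(CC(=O)N2[C@@H](Cc3ccccc3)COC2=O)c(Br)c(OC)c1
F7 | step 9 | (4S)-4-benzyl-3-[(2S,3S)-2-[2-bromo-3-methoxy-5-(3-methoxy-3-oxopropyl)phenyl]-3-hydroxy-3-(3-methoxy-4-methylsulfonyloxyphenyl)propanoyl]-1,3-oxazolidin-2-one | COc1cc([C@@H](O)[C@@H](C(=O)N3[C@@H](Cc4ccccc4)COC3=O)c2cc(CCC(=O)OC)cc(OC)c2Br)ccc1OS(C)(=O)=O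
F8 | step 9 | methyl 3-{4-bromo-3-[(2R,3S)-1,3-dihydroxy-3-(3-methoxy-4-methylsulfonyloxyphenyl)propan-2-yl]-5-methoxyphenyl}propanoate | COc1cc([C@@H](O)[C@@H](CO)c2cc(CCC(=O)OC)cc(OC)c2Br)ccc1OS(C)(=O)=O
F9 | step 9 | methyl 3-{4-bromo-3-[(2R,3S)-1-(tert-butyldimethylsilyloxy)-3-hydroxy-3-(3-methoxy-4-methylsulfonyloxyphenyl)propan-2-yl]-5-methoxyphenyl}propanoate | COc1cc([C@@H](O)[C@@H](CO[Si](C)(C)C(C)(C)C)c2cc(CCC(=O)OC)cc(OC)c2Br)ccc1OS(C)(=O)=O
F10 | step 7 | methyl (2R,3R)-3-(3-methoxy-4-methylsulfonyloxyphenyl)oxirane-2-carboxylate | COc1cc([C@H]2O[C@H]2C(=O)OC)ccc1OS(C)(=O)=O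
F11 | step 13 | 4-[(2S,3R)-3-(tert-butyldimethylsilyloxymethyl)-5-(3-hydroxypropyl)-7-methoxy-2,3-dihydro-1-benzofuran-2-yl]-2-methoxyphenol | COc1cc([C@H]2Oc3c(OC)cc(CCCO)cc3[C@@H]2CO[Si](C)(C)C(C)(C)C)ccc1O
F12 | step 13 | 3-[(2S,3R)-2-(4-benzyloxy-3-methoxyphenyl)-3-(tert-butyldimethylsilyloxymethyl)-7-methoxy-2,3-dihydro-1-benzofuran-5-yl]propan-1-ol | COc1cc([C@H]2Oc3c(OC)cc(CCCO)cc3[C@@H]2CO[Si](C)(C)C(C)(C)C)ccc1OCc4ccccc4
F13 | step 13 | sodium 3-[(2S,3R)-2-(4-benzyloxy-3-methoxyphenyl)-3-(tert-butyldimethylsilyloxymethyl)-7-methoxy-2,3-dihydro-1-benzofuran-5-yl]propyl sulfate | COc1cc([C@H]2Oc3c(OC)cc(CCCOS(=O)(=O)[O-])cc3[C@@H]2CO[Si](C)(C)C(C)(C)C)ccc1OCc4ccccc4.[Na+]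
F14 | step 13 | sodium 3-[(2S,3R)-2-(4-benzyloxy-3-methoxyphenyl)-3-(hydroxymethyl)-7-methoxy-2,3-dihydro-1-benzofuran-5-yl]propyl sulfate | COc1cc([C@H]2Oc3c(OC)cc(CCCOS(=O)(=O)[O-])cc3[C@@H]2CO)ccc1OCc4ccccc4.[Na+]
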